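**Retrosynthetic overview**
1. The target has one ring, closed last as in the presumed biogenesis of the Plocamium/Pantoneura pyranoids: the side-chain carbinol oxygen captures the CHBr2-bearing end of an acyclic halogenated allyl cation. The cation is released from an allylic alcohol by Re2O7, so only the six-membered closure is open (Br+ on the corresponding bromodiene would also open the furanoid 5-endo channel).
2. Acyclic ene-diol ⇐ LiCHBr2 addition to an (E)-enal ⇐ cross-metathesis of a homoallylic dichlorohydrin and methacrolein.
3. Dichlorohydrin ⇐ Brown allylboration of (R)-2,3-dichloro-2-methylpropanal ⇐ catalytic enantioselective dichlorination of methallyl alcohol.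
4. Stereocentres: quaternary C–Cl (step 1, catalyst control), carbinol (step 2, reagent control), ring C2 (step 5, 2,6-trans).

Assumption: in step 1 the ligand antipode that gives (R)-2 is used (the sense on this small substrate is not known and must be confirmed once by correlation), and (−)-Ipc2B(allyl) means the reagent of the (+)-α-pinene series.

**Step 1**
Reactants: 1 2-methylprop-2-en-1-ol (methallyl alcohol)
Product: 2 (R)-2,3-dichloro-2-methylpropan-1-ol
Conditions: t-BuOCl (1.2 equiv), ClTi(OiPr)3 (1.1 equiv), chiral tridentate Schiff-base ligand (20 mol %), hexanes, −20 °C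
Reagents that add atoms: tert-butyl hypochlorite, CC(C)(C)OCl; chlorotitanium triisopropoxide ClTi(OiPr)3, CC(C)O[Ti](Cl)(OC(C)C)OC(C)C
Why: Titanium-templated catalytic enantioselective dichlorination of an allylic alcohol (Burns type), in which the chiral Ti-alkoxide complex delivers chloride to the tertiary carbon while t-BuOCl supplies Cl+ to the CH2 terminus, so the ligand antipode fixes the (R) quaternary chloride.

**Step 2**
Reactants: 2 (R)-2,3-dichloro-2-methylpropan-1-ol; 3 (−)-B-allyldiisopinocampheylborane
Product: 5 (2R,3S)-1,2-dichloro-2-methylhex-5-en-3-ol, via (R)-2,3-dichloro-2-methylpropanal 4 (not isolated)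
Conditions: (COCl)2, DMSO, CH2Cl2, −78 °C, then Et3N, −78 to −20 °C; recool, 3 (1.2 equiv, pentane), −78 °C; HOCH2CH2NH2 work-up
Reagents that add atoms: (−)-B-allyldiisopinocampheylborane (3), C=CCB([C@@H]1C[C@@H]2C[C@@H](C2(C)C)[C@H]1C)[C@@H]1C[C@@H]2C[C@@H](C2(C)C)[C@H]1C
Why: Swern oxidation gives the non-enolisable, volatile α-chloro aldehyde, which is trapped in the same flask by Brown asymmetric allylboration through a chair Zimmerman–Traxler transition state, where the Ipc groups set (3S) by reagent control because the Me/CH2Cl pair gives little competing substrate bias.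

**Step 3**
Reactants: 5 (2R,3S)-1,2-dichloro-2-methylhex-5-en-3-ol; 6 methacrolein (2-methylprop-2-enal)
Product: 7 (2E,5S,6R)-6,7-dichloro-5-hydroxy-2,6-dimethylhept-2-enal
Conditions: 6 (5 equiv), second-generation Hoveyda–Grubbs catalyst RuCl2(H2IMes)(=CH-C6H4-2-OiPr) (5 mol %), CH2Cl2, 40 °C
Reagents that add atoms: methacrolein (6), CC(=C)C=O
Why: Olefin cross-metathesis of a type-1 terminal alkene and excess methacrolein gives the thermodynamic (E)-trisubstituted enal and ethene, leaving the tertiary chloride, the free hydroxyl and both stereocentres untouched.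

**Step 4**
Reactants: 7 (2E,5S,6R)-6,7-dichloro-5-hydroxy-2,6-dimethylhept-2-enal; 8 dibromomethane
Product: 9 (3E,6S,7R)-1,1-dibromo-7,8-dichloro-3,7-dimethyloct-3-ene-2,6-diol (both C2 epimers)
Conditions: CH2Br2 (3 equiv), LDA (2.5 equiv), THF, −78 °C (LiCHBr2 preformed), then 7; AcOH quench at −78 °C
Reagents that add atoms: dibromomethane (8), BrCBr
Why: 1,2-Addition of the carbenoid dibromomethyllithium to the enal installs the CHBr2 carbinol; the first equivalent only deprotonates the hydroxyl, the lithium chlorohydrin alkoxide does not close to an epoxide at −78 °C, and the new carbinol centre (about 1:1) is erased in step 5.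

**Step 5**
Reactants: 9 (3E,6S,7R)-1,1-dibromo-7,8-dichloro-3,7-dimethyloct-3-ene-2,6-diol
Product: 12 (2S,6S)-2-(dibromomethyl)-6-[(2R)-1,2-dichloropropan-2-yl]-3-methyl-5,6-dihydro-2H-pyran, via transposed 3,5-diol 10 (not isolated), via allyl cation 11 (not isolated)
Conditions: Re2O7 (5 mol %), HFIP/CH2Cl2 (1:4), 0 °C to rt
Reagents that add atoms: none
Why: Proposed new method: Re2O7 converts the allylic carbinol of 9 into its perrhenate, 1,3-transposes it to 10 and ionises it in HFIP to the cisoid allyl cation 11, for which attack of the C3 hydroxyl on the CHBr2-bearing C7 is the only ring-size-allowed closure (C5 would give an oxetane and no 5-endo furanoid channel exists), and the boat-like SN1′ transition state that keeps the dichloropropyl group pseudo-equatorial and CHBr2 syn to the vinylic methyl delivers the 2,6-trans (2S) centre, which is also the thermodynamic isomer because pseudo-axial CHBr2 avoids A(1,2) strain against the C3 methyl; the closest known reaction type is Re2O7-catalysed allylic transposition and dehydrative cycloetherification of monoallylic diols.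

**Compound list**
1 | 2-methylprop-2-en-1-ol (methallyl alcohol) | CC(=C)CO | starting material
2 | (R)-2,3-dichloro-2-methylpropan-1-ol | OC[C@@](C)(Cl)CCl | intermediate
3 | (−)-B-allyldiisopinocampheylborane, (−)-Ipc2B(allyl) | C=CCB([C@@H]1C[C@@H]2C[C@@H](C2(C)C)[C@H]1C)[C@@H]1C[C@@H]2C[C@@H](C2(C)C)[C@H]1C | starting material
4 | (R)-2,3-dichloro-2-methylpropanal | O=C[C@@](C)(Cl)CCl | intermediate
5 | (2R,3S)-1,2-dichloro-2-methylhex-5-en-3-ol | C=CC[C@H](O)[C@@](C)(Cl)CCl | intermediate
6 | methacrolein (2-methylprop-2-enal) | CC(=C)C=O | starting material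
7 | (2E,5S,6R)-6,7-dichloro-5-hydroxy-2,6-dimethylhept-2-enal | O=C/C(C)=C/C[C@H](O)[C@@](C)(Cl)CCl | intermediate
8 | dibromomethane | BrCBr | starting material
9 | (3E,6S,7R)-1,1-dibromo-7,8-dichloro-3,7-dimethyloct-3-ene-2,6-diol (both C2 epimers) | BrC(Br)C(O)/C(C)=C/C[C@H](O)[C@@](C)(Cl)CCl | intermediate
10 | (2R,3S,6E)-8,8-dibromo-1,2-dichloro-2,6-dimethyloct-6-ene-3,5-diol (both C5 epimers) | BrC(Br)/C=C(C)/C(O)C[C@H](O)[C@@](C)(Cl)CCl | intermediate
11 | (2R,3S)-8,8-dibromo-1,2-dichloro-3-hydroxy-2,6-dimethyloct-6-en-5-ylium (C5–C7 allyl cation) | BrC(Br)C=C(C)[CH+]C[C@H](O)[C@@](C)(Cl)CCl | intermediate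
12 | (2S,6S)-2-(dibromomethyl)-6-[(2R)-1,2-dichloropropan-2-yl]-3-methyl-5,6-dihydro-2H-pyran | CC1=CC[C@@H]([C@@](C)(Cl)CCl)O[C@@H]1C(Br)Br | target

**Totals**
Total step count: 5. Longest linear sequence: 5 steps (1 → 2 → 5 → 7 → 9 → 12).

**Steps most likely to fail**

1. Step 5. The allyl cation is destabilised by CHBr2, so E1 loss to dienes or slow closure may win over cyclisation.

2. Step 1. The ee and the sense of induction on the smallest 2-substituted allylic alcohol are unproven. The fallback reverses the order in which the two side-chain stereocentres are made. It sets out from 6: Brown allylboration of 6 using 3 gives (S)-2-methylhexa-1,5-dien-3-ol F1. Cross-metathesis of F1 and more 6 gives (2E,5S)-5-hydroxy-2,6-dimethylhepta-2,6-dienal F2. Dichlorination of the isopropenyl group of F2 using Et4NCl3 at −78 °C (1,2-induction from the carbinol, enal alkene inert, diastereomers separated) rejoins the route at 7. The sense of this 1,2-induction is itself uncertain, which is why it is the fallback and not the main line.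

3. Step 4. The lithium alkoxide of the chlorohydrin may close to an epoxide, or the carbenoid may enolise the enal. The fallback keeps the base-sensitive fragment away from the carbenoid. It sets out from 6 and 5: dibromomethyllithium is added to 6 to give 1,1-dibromo-3-methylbut-3-en-2-ol F3. Cross-metathesis of 5 and excess F3 (second-generation Hoveyda–Grubbs catalyst; the alkene geometry is irrelevant because step 5 equilibrates it) comes back to the route at 9.

**Further compounds**
F1 | step 1 | (S)-2-methylhexa-1,5-dien-3-ol | C=CC[C@H](O)C(C)=C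
F2 | step 1 | (2E,5S)-5-hydroxy-2,6-dimethylhepta-2,6-dienal | O=C/C(C)=C/C[C@H](O)C(C)=C
F3 | step 4 | 1,1-dibromo-3-methylbut-3-en-2-ol (racemic) | OC(C(Br)Br)C(C)=C
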